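**Retrosynthetic overview**

1. Last disconnection: the C7–C8 bond of the allylic alcohol (C7 = carbinol carbon), by Nozaki–Hiyama–Kishi coupling of ring A aldehyde 10 with ring B (E)-vinyl iodide 18.
2. Ring A (C1 = CH, C2 = CMe2, C3=C4, C5 = CH2, C6 = C(=CH2)): the C1–C2 bond is made by Ireland–Claisen rearrangement of the silyl ketene acetal of δ-lactone 5, which closes the carbocycle as it opens the lactone (a temporary ring).
3. Enabling feature: C7 (at acid level)–C1–C2(Me)2–C3=C4 is a γ,δ-unsaturated acid, and C4 is tied back to C1 through C5 and C6, so the allylic oxygen on C4 and the acyl carbon fit in one six-membered lactone; the exocyclic C6=CH2 makes the lactone α-CH2 the only acidic site.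
4. Stereo relay: one center of 5 is set by catalytic asymmetric 2-bromoallylation of prenal and passed to C1 (step 3) and then to C7 (step 11). In ring B, a proline aminoxylation desymmetrizes the cyclohexanone, and Appel inversion and Cornforth-type methyl addition give the all-cis bromohydrin.
5. Order of rings: ring B is bought (cyclohexanone ketal 11), ring A is formed in step 3, the two are joined in step 11.

Key step: step 3

Assumption: in step 1 the ligand enantiomer is the one that gives the 4S alcohol (to be checked by Mosher ester analysis of 3); 11 is taken as a commercial building block.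

**Route**

Step 1
Reactants: 1 3-methylbut-2-enal
Product: 3 (4S)-2-bromo-6-methylhepta-1,5-dien-4-ol, via trimethylsilyl ether 2 (not isolated)
Conditions: 2,3-dibromoprop-1-ene, CrCl2 (10 mol %), (S)-N-[2-(4-isopropyl-4,5-dihydro-1,3-oxazol-2-yl)-6-methylphenyl]methanesulfonamide (12 mol %), Et3N, Mn powder, TMSCl, THF, 0 °C to rt; then K2CO3, MeOH
Reagents that add atoms: 2,3-dibromoprop-1-ene, C=C(Br)CBr
Why: Catalytic asymmetric Nozaki–Hiyama allylation: Mn turns over the chromium catalyst, the allylic (not the vinylic) C–Br bond gives a 2-bromoallylchromium species that adds 1,2 to the enal through a closed six-membered transition state on the chiral sulfonamide–oxazoline complex, which sets the carbinol center as S, and TMSCl frees the catalyst from the alkoxide.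

Step 2
Reactants: 3 (4S)-2-bromo-6-methylhepta-1,5-dien-4-ol
Product: 5 (6S)-4-methylidene-6-(2-methylprop-1-en-1-yl)oxan-2-one, via hydroxy ester 4 (not isolated)
Conditions: BrZnCH2CO2Et (2.5 equiv, from ethyl bromoacetate and Zn dust), Pd(dba)2 (5 mol %), 1,2,3,4,5-pentaphenyl-1'-(di-tert-butylphosphino)ferrocene (5 mol %), THF, rt to 50 °C; then PPTS (cat.), toluene, 50 °C
Reagents that add atoms: bromo(2-ethoxy-2-oxoethyl)zinc, CCOC(=O)C[Zn]Br
Why: Palladium-catalysed Negishi-type coupling of the Reformatsky reagent with the 2-bromo-1-alkene puts the CH2CO2Et arm on the 1,1-disubstituted alkene without shifting it into conjugation, and mild acid then closes the δ-lactone by transesterification, which does not touch the carbinol center.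

Step 3
Reactants: 5 (6S)-4-methylidene-6-(2-methylprop-1-en-1-yl)oxan-2-one
Product: 8 (1R)-2,2-dimethyl-6-methylidenecyclohex-3-ene-1-carboxylic acid, via silyl ketene acetal 6 (not isolated), via silyl ester 7 (not isolated)
Conditions: LDA, THF, −78 °C; TBSCl, HMPA, −78 to 0 °C; toluene, 100 °C; then 1 M aq HCl, THF, 0 °C
Reagents that add atoms: none
Why: LDA removes a proton from the doubly activated α-CH2 (α to C=O and allylic to the exocyclic methylene) and TBSCl traps the enolate on oxygen as cyclic silyl ketene acetal 6, in which the endocyclic C=C(OSi)–O unit and the 2-methylprop-1-enyl group on the carbinol carbon form an allyl vinyl ether; heating drives the [3,3]-sigmatropic shift (Ireland–Claisen) that forms C1–C2 and breaks the lactone C–O bond to give silyl ester 7, which is hydrolysed on work-up. The closest known reaction type is the Ireland–Claisen rearrangement of silyl ketene acetals of δ-lactones that carry an alkenyl group on the carbinol carbon, which gives cyclohex-3-enecarboxylic acids. Ring A closes in a concerted, suprafacial six-centre process through the boat-like transition state that the six-membered ketene acetal ring enforces, and this is also why the new C3=C4 bond can only be cis. The new stereocenter C1 is controlled by the lactone carbinol center alone: the alkenyl group can reach only the face of the ketene acetal on which the ring holds it, so (S)-5 should give (R)-8 with full chirality transfer, and because the migrating terminus is CMe2 the quaternary carbon C2 raises no second stereochemical issue. The step needs α-deprotonation and a [3,3] shift of the allyl vinyl ether in preference to Cope rearrangement of the 1,5-diene that is also present; the acidity of the α-CH2 and the rate advantage of the electron-rich ketene acetal secure both, and the neutral silyl ester keeps the α-CH from epimerizing or the exocyclic alkene from moving into conjugation.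

Step 4
Reactants: 8 (1R)-2,2-dimethyl-6-methylidenecyclohex-3-ene-1-carboxylic acid
Product: 9 [(1R)-2,2-dimethyl-6-methylidenecyclohex-3-en-1-yl]methanol
Conditions: LiAlH4, Et2O, 0 °C to rt
Reagents that add atoms: none
Why: Hydride reduction of the carboxylic acid (first deprotonated to the carboxylate, so the α-CH is not enolized) should give the primary alcohol with C1 and both alkenes unchanged.

Step 5
Reactants: 9 [(1R)-2,2-dimethyl-6-methylidenecyclohex-3-en-1-yl]methanol
Product: 10 (1R)-2,2-dimethyl-6-methylidenecyclohex-3-ene-1-carbaldehyde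
Conditions: Dess–Martin periodinane, NaHCO3, CH2Cl2, 0 °C; used crude
Reagents that add atoms: none
Why: Dess–Martin oxidation under buffered, non-basic conditions should give the β,γ-unsaturated aldehyde without epimerization at C1 or migration of the exocyclic double bond, provided it is used at once.

Step 6
Reactants: 11 8-ethynyl-1,4-dioxaspiro[4.5]decane
Product: 13 8-[(1E)-1-iodoprop-1-en-2-yl]-1,4-dioxaspiro[4.5]decane, via vinylalane 12 (not isolated)
Conditions: AlMe3 (3 equiv), Cp2ZrCl2 (0.25 equiv), H2O (1.5 equiv), CH2Cl2, −25 °C; then I2, THF, −25 to 0 °C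
Reagents that add atoms: trimethylaluminium, C[Al](C)C; iodine, II
Why: Zirconium-catalysed (Negishi) carboalumination adds CH3 and Al syn across the terminal alkyne with Al on the terminal carbon, and iodinolysis of the C–Al bond with retention should give the E-iodide; the low temperature of the water-accelerated variant spares the ketal.

Step 7
Reactants: 13 8-[(1E)-1-iodoprop-1-en-2-yl]-1,4-dioxaspiro[4.5]decane
Product: 14 4-[(1E)-1-iodoprop-1-en-2-yl]cyclohexan-1-one
Conditions: 1 M aq HCl, THF, rt
Reagents that add atoms: water, O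
Why: Acid-catalysed ketal hydrolysis frees the ketone, the vinyl iodide being stable to dilute aqueous acid.

Step 8
Reactants: 14 4-[(1E)-1-iodoprop-1-en-2-yl]cyclohexan-1-one
Product: 16 (2R,4S)-2-hydroxy-4-[(1E)-1-iodoprop-1-en-2-yl]cyclohexan-1-one, via aminooxy ketone 15 (not isolated)
Conditions: L-proline (30 mol %), PhNO (slow addition), DMSO, rt; then CuSO4·5H2O (0.3 equiv), MeOH, 0 °C
Reagents that add atoms: nitrosobenzene, O=Nc1ccccc1
Why: Proline-catalysed α-aminoxylation through the enamine desymmetrizes the ketone, L-proline delivering oxygen to give the 2R center by axial attack on the half-chair with the 4-substituent equatorial (C–O trans to the side chain, which also fixes C4 as S), and CuSO4 in MeOH cleaves the N–O bond without touching the ketol.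

Step 9
Reactants: 16 (2R,4S)-2-hydroxy-4-[(1E)-1-iodoprop-1-en-2-yl]cyclohexan-1-one
Product: 17 (2S,4S)-2-bromo-4-[(1E)-1-iodoprop-1-en-2-yl]cyclohexan-1-one
Conditions: CBr4, PPh3, 2,6-lutidine, CH2Cl2, −20 to 0 °C
Reagents that add atoms: tetrabromomethane, BrC(Br)(Br)Br
Why: Appel reaction: bromide displaces the oxyphosphonium group at the α-keto carbon by SN2 with inversion (the axial leaving group is aligned with the C=O π system), turning the trans ketol into the cis, diequatorial bromoketone.

Step 10
Reactants: 17 (2S,4S)-2-bromo-4-[(1E)-1-iodoprop-1-en-2-yl]cyclohexan-1-one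
Product: 18 (1R,2S,4S)-2-bromo-4-[(1E)-1-iodoprop-1-en-2-yl]-1-methylcyclohexan-1-ol
Conditions: MeMgBr, anhydrous CeCl3, THF, −78 °C; aq NH4Cl quench at −78 °C
Reagents that add atoms: methylmagnesium bromide, C[Mg]Br
Why: 1,2-Addition of the non-basic organocerium reagent should occur anti to the C–Br bond (Cornforth or polar Felkin–Anh model; equatorial attack on the diequatorial chair and axial attack on the diaxial chair give the same product), so CH3 ends trans and OH cis to Br, and the tertiary center is relayed from the C–Br center.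

Step 11
Reactants: 10 (1R)-2,2-dimethyl-6-methylidenecyclohex-3-ene-1-carbaldehyde; 18 (1R,2S,4S)-2-bromo-4-[(1E)-1-iodoprop-1-en-2-yl]-1-methylcyclohexan-1-ol
Product: 19 (1R,2S,4S)-2-bromo-4-[(2E,4R)-4-[(1R)-2,2-dimethyl-6-methylidenecyclohex-3-en-1-yl]-4-hydroxybut-2-en-2-yl]-1-methylcyclohexan-1-ol
Conditions: CrCl2 (4 equiv), NiCl2 (2 mol %), DMSO–THF, rt
Reagents that add atoms: none
Why: Nozaki–Hiyama–Kishi coupling: the alkenylchromium reagent formed from the vinyl iodide under nickel catalysis adds to the aldehyde with retention of the E geometry and, by the Felkin–Anh model (CMe2 as the large group anti to the nucleophile, attack past H), should give the 7R alcohol, while the free tertiary OH, the secondary bromide and the epimerizable α-CH tolerate the neutral conditions.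

**Compound list**

1 | 3-methylbut-2-enal | CC(C)=CC=O | starting material
2 | {[(4S)-2-bromo-6-methylhepta-1,5-dien-4-yl]oxy}trimethylsilane | CC(C)=C[C@@H](O[Si](C)(C)C)CC(Br)=C | intermediate
3 | (4S)-2-bromo-6-methylhepta-1,5-dien-4-ol | CC(C)=C[C@@H](O)CC(Br)=C | intermediate
4 | ethyl (5S)-5-hydroxy-7-methyl-3-methylideneoct-6-enoate | CC(C)=C[C@@H](O)CC(=C)CC(=O)OCC | intermediate
5 | (6S)-4-methylidene-6-(2-methylprop-1-en-1-yl)oxan-2-one | CC(C)=C[C@@H]1CC(=C)CC(=O)O1 | intermediate
6 | tert-butyl(dimethyl){[(2S)-4-methylidene-2-(2-methylprop-1-en-1-yl)-3,4-dihydro-2H-pyran-6-yl]oxy}silane | CC(C)=C[C@@H]1CC(=C)C=C(O[Si](C)(C)C(C)(C)C)O1 | intermediate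
7 | tert-butyl(dimethyl)silyl (1R)-2,2-dimethyl-6-methylidenecyclohex-3-ene-1-carboxylate | C=C1CC=CC(C)(C)[C@@H]1C(=O)O[Si](C)(C)C(C)(C)C | intermediate
8 | (1R)-2,2-dimethyl-6-methylidenecyclohex-3-ene-1-carboxylic acid | C=C1CC=CC(C)(C)[C@@H]1C(=O)O | intermediate
9 | [(1R)-2,2-dimethyl-6-methylidenecyclohex-3-en-1-yl]methanol | C=C1CC=CC(C)(C)[C@@H]1CO | intermediate
10 | (1R)-2,2-dimethyl-6-methylidenecyclohex-3-ene-1-carbaldehyde | C=C1CC=CC(C)(C)[C@@H]1C=O | intermediate
11 | 8-ethynyl-1,4-dioxaspiro[4.5]decane | C#CC1CCC2(CC1)OCCO2 | starting material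
12 | [(1E)-2-(1,4-dioxaspiro[4.5]decan-8-yl)prop-1-en-1-yl]dimethylalumane | C[Al](C)/C=C(\C)C1CCC2(CC1)OCCO2 | intermediate
13 | 8-[(1E)-1-iodoprop-1-en-2-yl]-1,4-dioxaspiro[4.5]decane | I/C=C(\C)C1CCC2(CC1)OCCO2 | intermediate
14 | 4-[(1E)-1-iodoprop-1-en-2-yl]cyclohexan-1-one | I/C=C(\C)C1CCC(=O)CC1 | intermediate
15 | (2R,4S)-4-[(1E)-1-iodoprop-1-en-2-yl]-2-[(phenylamino)oxy]cyclohexan-1-one | I/C=C(\C)[C@H]1CCC(=O)[C@H](ONc2ccccc2)C1 | intermediate
16 | (2R,4S)-2-hydroxy-4-[(1E)-1-iodoprop-1-en-2-yl]cyclohexan-1-one | I/C=C(\C)[C@H]1CCC(=O)[C@H](O)C1 | intermediate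
17 | (2S,4S)-2-bromo-4-[(1E)-1-iodoprop-1-en-2-yl]cyclohexan-1-one | I/C=C(\C)[C@H]1CCC(=O)[C@@H](Br)C1 | intermediate
18 | (1R,2S,4S)-2-bromo-4-[(1E)-1-iodoprop-1-en-2-yl]-1-methylcyclohexan-1-ol | I/C=C(\C)[C@H]1CC[C@@](C)(O)[C@@H](Br)C1 | intermediate
19 | (1R,2S,4S)-2-bromo-4-[(2E,4R)-4-[(1R)-2,2-dimethyl-6-methylidenecyclohex-3-en-1-yl]-4-hydroxybut-2-en-2-yl]-1-methylcyclohexan-1-ol | C=C1CC=CC(C)(C)[C@@H]1[C@H](O)/C=C(\C)[C@H]1CC[C@@](C)(O)[C@@H](Br)C1 | target

Total step count: 11.
Longest linear sequence: 6 steps (steps 1–5 and 11, or steps 6–10 and 11).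

**Steps most likely to fail**

Step 9. The α-stereocenter may be lost by enolization or by bromide exchange on the product during phosphonium activation, and inversion may be incomplete. The fallback sets out from 16. The ketol is converted into its triflate, (1R,5S)-5-[(1E)-1-iodoprop-1-en-2-yl]-2-oxocyclohexyl trifluoromethanesulfonate F2 (Tf2O, 2,6-di-tert-butyl-4-methylpyridine, CH2Cl2, −78 °C). This isolated sulfonate is displaced with Bu4NBr (1.0 equiv, CH2Cl2, −40 °C) under kinetic control, where the triflate should react far faster than the bromoketone exchanges. The sequence comes back to the route at 17.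

Step 8. The enamine may take up oxygen with poor trans/cis selectivity (equatorial against axial delivery), or the ketol may equilibrate by ketol shift. The fallback sets out from 14. Enantioselective deprotonation with a chiral lithium amide (lithium bis[(R)-1-phenylethyl]amide or its enantiomer, TMSCl in-situ quench, THF, −100 °C) gives the silyl enol ether, trimethyl({(4S)-4-[(1E)-1-iodoprop-1-en-2-yl]cyclohex-1-en-1-yl}oxy)silane F1. The lithium enolate is regenerated with MeLi (THF, −78 °C) and hydroxylated with 2-(phenylsulfonyl)-3-phenyloxaziridine, axial attack placing oxygen trans to the side chain. The sequence comes back at 16.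

Step 11. The addition to the α-branched aldehyde may show poor facial selectivity at the carbinol carbon. The fallback sets out from 10 and 18. The coupling is run as in step 11 without regard to the carbinol configuration, so the crude product also holds the 7S epimer, (1R,2S,4S)-2-bromo-4-[(2E,4S)-4-[(1R)-2,2-dimethyl-6-methylidenecyclohex-3-en-1-yl]-4-hydroxybut-2-en-2-yl]-1-methylcyclohexan-1-ol F3. The alcohol mixture is oxidized with Dess–Martin periodinane (NaHCO3, CH2Cl2, 0 °C) to the enone, (2E)-3-[(1S,3S,4R)-3-bromo-4-hydroxy-4-methylcyclohexyl]-1-[(1R)-2,2-dimethyl-6-methylidenecyclohex-3-en-1-yl]but-2-en-1-one F4. Corey–Bakshi–Shibata reduction (2-methyl-CBS-oxazaborolidine, catecholborane, toluene, −78 °C; catalyst enantiomer chosen for the 7R alcohol) sets the carbinol center by reagent control. The sequence comes back at 19.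

Further compounds
F1 | step 8 | trimethyl({(4S)-4-[(1E)-1-iodoprop-1-en-2-yl]cyclohex-1-en-1-yl}oxy)silane | I/C=C(\C)[C@H]1CCC(O[Si](C)(C)C)=CC1
F2 | step 9 | (1R,5S)-5-[(1E)-1-iodoprop-1-en-2-yl]-2-oxocyclohexyl trifluoromethanesulfonate | I/C=C(\C)[C@H]1CCC(=O)[C@H](OS(=O)(=O)C(F)(F)F)C1
F3 | step 11 | (1R,2S,4S)-2-bromo-4-[(2E,4S)-4-[(1R)-2,2-dimethyl-6-methylidenecyclohex-3-en-1-yl]-4-hydroxybut-2-en-2-yl]-1-methylcyclohexan-1-ol | C=C1CC=CC(C)(C)[C@@H]1[C@@H](O)/C=C(\C)[C@H]1CC[C@@](C)(O)[C@@H](Br)C1
F4 | step 11 | (2E)-3-[(1S,3S,4R)-3-bromo-4-hydroxy-4-methylcyclohexyl]-1-[(1R)-2,2-dimethyl-6-methylidenecyclohex-3-en-1-yl]but-2-en-1-one | C=C1CC=CC(C)(C)[C@@H]1C(=O)/C=C(\C)[C@H]1CC[C@@](C)(O)[C@@H](Br)C1
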